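Ring atoms are numbered C1 (bearing the acrylate) through C4(OH), C5(OAc), C8=C9, C10, C11=C12, C13(OH) to C14. The 14-membered ring is closed last at the doubly allylic C9–C10 bond. The seco-precursor carries a C9 alkenylstannane and, in place of the C11=C12 alkene and C13 carbinol, a C12–C13 epoxide bearing the C10=C11 vinyl group. A zerovalent-palladium SN2′ Stille coupling forms C9–C10, creates the E C11=C12 alkene and releases the C13 hydroxyl in one operation, exploiting the 1,4-relationship of C10 and O13 in the skipped diene. The C13–C14–C1–C4 backbone and the C1 and C4 stereocentres derive from (R)-carvone by reductive aldol and Baeyer–Villiger cleavage.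

Key step: step 19

Remark: the aldol of step 3 is expected to give both C5 epimers of 8; they are carried together because C5 becomes a ketone in step 5 and is reset in step 6.

Step 1
Reactants: 1 pent-4-yn-1-ol
Product: 3 (4E)-5-bromo-4-methylpent-4-en-1-ol, via alkenylalane 2 (not isolated)
Conditions: AlMe3 (3 equiv), Cp2ZrCl2 (0.25 equiv), CH2Cl2, 0 °C to rt; then N-bromosuccinimide, THF, −30 °C
Reagents that add atoms: trimethylaluminium C[Al](C)C; N-bromosuccinimide O=C1CCC(=O)N1Br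
Why: Negishi zirconium-catalysed syn-methylalumination of the terminal alkyne puts the methyl on C8 and aluminium on C9, and brominolysis with retention should give the E alkenyl bromide.

Step 2
Reactants: 3 (4E)-5-bromo-4-methylpent-4-en-1-ol
Product: 4 (4E)-5-bromo-4-methylpent-4-enal
Conditions: TEMPO (10 mol %), PhI(OAc)2, CH2Cl2, rt
Reagents that add atoms: none
Why: The TEMPO/PhI(OAc)2 oxidation of a primary alcohol stops at the aldehyde and leaves the alkenyl bromide untouched.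

Step 3
Reactants: 5 (R)-carvone; 4 (4E)-5-bromo-4-methylpent-4-enal
Product: 8 (2R,5R)-2-[(1RS,4E)-5-bromo-4-methyl-1-(trimethylsilyloxy)pent-4-en-1-yl]-2-methyl-5-(prop-1-en-2-yl)cyclohexan-1-one, via lithium enolate 6 (not isolated), via lithium aldolate 7 (not isolated)
Conditions: LiBH(s-Bu)3 (1.0 equiv), THF, −78 °C; then 4, −78 °C; then Me3SiCl, Et3N, −78 to −30 °C
Reagents that add atoms: chlorotrimethylsilane C[Si](C)(C)Cl
Why: Conjugate hydride reduction gives the regiodefined enolate, whose aldol addition should occur by axial attack on the half-chair with the C1 propenyl group equatorial, so that the new C4–C5 bond is cis to that group (this sets the quaternary C4), while O-silylation blocks the retro-aldol.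

Step 4
Reactants: 8 (2R,5R)-2-[(1RS,4E)-5-bromo-4-methyl-1-(trimethylsilyloxy)pent-4-en-1-yl]-2-methyl-5-(prop-1-en-2-yl)cyclohexan-1-one
Product: 10 (4R,7R)-7-[(1RS,4E)-5-bromo-1-hydroxy-4-methylpent-4-en-1-yl]-7-methyl-4-(prop-1-en-2-yl)oxepan-2-one, via silyl ether lactone 9 (not isolated)
Conditions: Me3SiOOSiMe3 (2.5 equiv), Me3SiOTf (20 mol %), CH2Cl2, −78 to −30 °C; then 1 M HCl, THF, 0 °C
Reagents that add atoms: bis(trimethylsilyl) peroxide C[Si](C)(C)OO[Si](C)(C)C
Why: Baeyer–Villiger oxidation with the silyl peroxide spares both alkenes, and the fully substituted C4 should migrate in preference to the C14 methylene and with retention, which turns the C4–C13 ring bond into the C4–O bond of the future tertiary carbinol with the R configuration.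

Step 5
Reactants: 10 (4R,7R)-7-[(1RS,4E)-5-bromo-1-hydroxy-4-methylpent-4-en-1-yl]-7-methyl-4-(prop-1-en-2-yl)oxepan-2-one
Product: 11 (4R,7R)-7-[(4E)-5-bromo-4-methylpent-4-enoyl]-7-methyl-4-(prop-1-en-2-yl)oxepan-2-one
Conditions: Dess–Martin periodinane, NaHCO3, CH2Cl2, rt
Reagents that add atoms: none
Why: Dess–Martin oxidation converts both C5 epimers into a single ketone.

Step 6
Reactants: 11 (4R,7R)-7-[(4E)-5-bromo-4-methylpent-4-enoyl]-7-methyl-4-(prop-1-en-2-yl)oxepan-2-one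
Product: 12 (4R,7R)-7-[(1S,4E)-5-bromo-1-hydroxy-4-methylpent-4-en-1-yl]-7-methyl-4-(prop-1-en-2-yl)oxepan-2-one
Conditions: (R)-2-methyl-CBS-oxazaborolidine (0.5 equiv), catecholborane, toluene, −78 °C
Reagents that add atoms: none
Why: In this Corey–Bakshi–Shibata reduction the catalyst should treat the quaternary C4 as the large group and the C6 methylene as the small one, so the (R)-catalyst should give the 5S alcohol, and catecholborane at low temperature touches neither the lactone nor the alkenes.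

Step 7
Reactants: 12 (4R,7R)-7-[(1S,4E)-5-bromo-1-hydroxy-4-methylpent-4-en-1-yl]-7-methyl-4-(prop-1-en-2-yl)oxepan-2-one
Product: 13 (3R,6R,7S,10E)-11-bromo-6,7-dihydroxy-6,10-dimethyl-3-(prop-1-en-2-yl)undec-10-enal
Conditions: i-Bu2AlH (2.3 equiv), CH2Cl2, −78 °C; aqueous potassium sodium tartrate (KNaC4H4O6)
Reagents that add atoms: none
Why: Half-reduction of the lactone with i-Bu2AlH stops at the aluminium hemiacetal, which on work-up should open to the C13 aldehyde and the free tertiary C4 hydroxyl.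

Step 8
Reactants: 13 (3R,6R,7S,10E)-11-bromo-6,7-dihydroxy-6,10-dimethyl-3-(prop-1-en-2-yl)undec-10-enal
Product: 14 (2E,5R,8R,9S,12E)-13-bromo-8,9-dihydroxy-2,8,12-trimethyl-5-(prop-1-en-2-yl)trideca-2,12-dienal
Conditions: Ph3P=C(CH3)CHO (1.3 equiv), toluene, 90 °C
Reagents that add atoms: 2-(triphenylphosphoranylidene)propanal CC(C=O)=P(c1ccccc1)(c1ccccc1)c1ccccc1
Why: The Wittig reaction with the stabilised ylide should give the E trisubstituted enal (C12=C13) and tolerates the free diol.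

Step 9
Reactants: 14 (2E,5R,8R,9S,12E)-13-bromo-8,9-dihydroxy-2,8,12-trimethyl-5-(prop-1-en-2-yl)trideca-2,12-dienal
Product: 15 (2E,5R,8R,9S,12E)-13-bromo-8-hydroxy-2,8,12-trimethyl-1-oxo-5-(prop-1-en-2-yl)trideca-2,12-dien-9-yl acetate
Conditions: Ac2O, pyridine, DMAP (cat.), CH2Cl2, 0 °C to rt
Reagents that add atoms: acetic anhydride CC(=O)OC(C)=O
Why: Acylation should select the secondary C5 hydroxyl because the tertiary C4 hydroxyl is too hindered to react.

Step 10
Reactants: 15 (2E,5R,8R,9S,12E)-13-bromo-8-hydroxy-2,8,12-trimethyl-1-oxo-5-(prop-1-en-2-yl)trideca-2,12-dien-9-yl acetate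
Product: 16 (2E,5R,8R,9S,12E)-13-bromo-1,8-dihydroxy-2,8,12-trimethyl-5-(prop-1-en-2-yl)trideca-2,12-dien-9-yl acetate
Conditions: NaBH4, CeCl3·7H2O, MeOH, −40 °C
Reagents that add atoms: none
Why: Luche reduction should give clean 1,2-reduction of the enal without touching the acetate.

Step 11
Reactants: 16 (2E,5R,8R,9S,12E)-13-bromo-1,8-dihydroxy-2,8,12-trimethyl-5-(prop-1-en-2-yl)trideca-2,12-dien-9-yl acetate
Product: 17 (2S,3S,5R,8R,9S,12E)-13-bromo-2,3-epoxy-1,8-dihydroxy-2,8,12-trimethyl-5-(prop-1-en-2-yl)tridec-12-en-9-yl acetate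
Conditions: Ti(OiPr)4, L-(+)-diethyl tartrate, t-BuOOH, 4 Å molecular sieves, CH2Cl2, −20 °C
Reagents that add atoms: tert-butyl hydroperoxide CC(C)(C)OO
Why: Sharpless asymmetric epoxidation acts only on the allylic alcohol and, with L-(+)-tartrate on this E 2-methyl-2-alkenol, should deliver oxygen under reagent control to the face that gives the (2S,3S)-epoxide, which fixes C13 as in the target.

Step 12
Reactants: 17 (2S,3S,5R,8R,9S,12E)-13-bromo-2,3-epoxy-1,8-dihydroxy-2,8,12-trimethyl-5-(prop-1-en-2-yl)tridec-12-en-9-yl acetate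
Product: 18 (2S,3S,5R,8R,9S,12E)-13-bromo-5-(3-chloroprop-1-en-2-yl)-2,3-epoxy-1,8-dihydroxy-2,8,12-trimethyltridec-12-en-9-yl acetate
Conditions: Ca(OCl)2, CO2 (solid), CH2Cl2/H2O, 0 °C
Reagents that add atoms: calcium hypochlorite [Ca+2].[O-]Cl.[O-]Cl
Why: Ene-type allylic chlorination with hypochlorous acid should take place at the propenyl group, the only electron-rich alkene left, with shift of the double bond towards the former methyl.

Step 13
Reactants: 18 (2S,3S,5R,8R,9S,12E)-13-bromo-5-(3-chloroprop-1-en-2-yl)-2,3-epoxy-1,8-dihydroxy-2,8,12-trimethyltridec-12-en-9-yl acetate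
Product: 19 (2S,3S,5R,8R,9S,12E)-13-bromo-2,3-epoxy-1,8-dihydroxy-2,8,12-trimethyl-5-(3-oxoprop-1-en-2-yl)tridec-12-en-9-yl acetate
Conditions: N-methylmorpholine N-oxide (4 equiv), NaI (cat.), MeCN, 40 °C
Reagents that add atoms: N-methylmorpholine N-oxide C[N+]1([O-])CCOCC1
Why: In this Kornblum-type oxidation the amine N-oxide displaces the allylic chloride and loss of N-methylmorpholine should give the 2-substituted acrolein.

Step 14
Reactants: 19 (2S,3S,5R,8R,9S,12E)-13-bromo-2,3-epoxy-1,8-dihydroxy-2,8,12-trimethyl-5-(3-oxoprop-1-en-2-yl)tridec-12-en-9-yl acetate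
Product: 20 2-[(2S,3S,5R,8R,9S,12E)-9-acetoxy-13-bromo-2,3-epoxy-1,8-dihydroxy-2,8,12-trimethyltridec-12-en-5-yl]prop-2-enoic acid
Conditions: NaClO2, NaH2PO4, 2-methylbut-2-ene, t-BuOH/H2O, 0 °C to rt
Reagents that add atoms: sodium chlorite [Na+].[O-]Cl=O
Why: Pinnick oxidation converts the enal into the acrylic acid without affecting the alcohols, the epoxide or the alkenes.

Step 15
Reactants: 20 2-[(2S,3S,5R,8R,9S,12E)-9-acetoxy-13-bromo-2,3-epoxy-1,8-dihydroxy-2,8,12-trimethyltridec-12-en-5-yl]prop-2-enoic acid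
Product: 21 (2S,3S,5R,8R,9S,12E)-13-bromo-2,3-epoxy-1,8-dihydroxy-5-(3-methoxy-3-oxoprop-1-en-2-yl)-2,8,12-trimethyltridec-12-en-9-yl acetate
Conditions: Me3SiCHN2, toluene/MeOH, 0 °C
Reagents that add atoms: (trimethylsilyl)diazomethane C[Si](C)(C)C=[N+]=[N-]
Why: Methylation of the carboxylic acid with the diazo reagent is neutral and leaves the acetate, the epoxide and the free hydroxyls alone.

Step 16
Reactants: 21 (2S,3S,5R,8R,9S,12E)-13-bromo-2,3-epoxy-1,8-dihydroxy-5-(3-methoxy-3-oxoprop-1-en-2-yl)-2,8,12-trimethyltridec-12-en-9-yl acetate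
Product: 22 (2S,3S,5R,8R,9S,12E)-2,3-epoxy-1,8-dihydroxy-5-(3-methoxy-3-oxoprop-1-en-2-yl)-2,8,12-trimethyl-13-(trimethylstannyl)tridec-12-en-9-yl acetate
Conditions: Me3SnSnMe3 (1.5 equiv), Pd(PPh3)4 (5 mol %), toluene, 90 °C
Reagents that add atoms: hexamethylditin C[Sn](C)(C)[Sn](C)(C)C
Why: Palladium-catalysed stannylation of the alkenyl bromide (a Stille coupling with a distannane) should proceed with retention of the E geometry and is placed here because the stannane would not survive the chlorination and chlorite steps.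

Step 17
Reactants: 22 (2S,3S,5R,8R,9S,12E)-2,3-epoxy-1,8-dihydroxy-5-(3-methoxy-3-oxoprop-1-en-2-yl)-2,8,12-trimethyl-13-(trimethylstannyl)tridec-12-en-9-yl acetate
Product: 23 (2R,3S,5R,8R,9S,12E)-2,3-epoxy-8-hydroxy-5-(3-methoxy-3-oxoprop-1-en-2-yl)-2,8,12-trimethyl-1-oxo-13-(trimethylstannyl)tridec-12-en-9-yl acetate
Conditions: Dess–Martin periodinane, NaHCO3, CH2Cl2, 0 °C
Reagents that add atoms: none
Why: Buffered Dess–Martin oxidation should give the epoxy aldehyde, which cannot epimerise because C12 is quaternary.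

Step 18
Reactants: 23 (2R,3S,5R,8R,9S,12E)-2,3-epoxy-8-hydroxy-5-(3-methoxy-3-oxoprop-1-en-2-yl)-2,8,12-trimethyl-1-oxo-13-(trimethylstannyl)tridec-12-en-9-yl acetate
Product: 24 (3S,4S,6R,9R,10S,13E)-3,4-epoxy-9-hydroxy-6-(3-methoxy-3-oxoprop-1-en-2-yl)-3,9,13-trimethyl-14-(trimethylstannyl)tetradeca-1,13-dien-10-yl acetate
Conditions: Ph3PCH3Br (1.3 equiv), KN(SiMe3)2 (1.2 equiv), THF, −78 to 0 °C
Reagents that add atoms: methyltriphenylphosphonium bromide C[P+](c1ccccc1)(c1ccccc1)c1ccccc1.[Br-]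
Why: Wittig methylenation of the reactive α,β-epoxy aldehyde at low temperature should install the C10=C11 vinyl group faster than the ylide attacks the acetate or the acrylate.

Step 19
Reactants: 24 (3S,4S,6R,9R,10S,13E)-3,4-epoxy-9-hydroxy-6-(3-methoxy-3-oxoprop-1-en-2-yl)-3,9,13-trimethyl-14-(trimethylstannyl)tetradeca-1,13-dien-10-yl acetate
Product: 25 methyl 2-[(1R,3S,4E,7E,11S,12R)-11-acetoxy-3,12-dihydroxy-4,8,12-trimethylcyclotetradeca-4,7-dien-1-yl]prop-2-enoate (target CNP0201062.1)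
Conditions: Pd2(dba)3·CHCl3 (10 mol %), AsPh3 (40 mol %), DMF/H2O (50:1), 0.002 M by slow addition, 25 to 40 °C
Reagents that add atoms: none
Why: Zerovalent palladium ionises the vinyl epoxide of 24 with inversion to a zwitterionic π-allylpalladium alkoxide spanning C10–C12, the C9 alkenyl group is then transferred from tin (helped by Sn–O bond formation with the C13 alkoxide) and reductive elimination at the unsubstituted terminus C10 forms the C9–C10 bond. The closest known reaction type is the Stille 1,4-coupling of vinyl epoxides with alkenylstannanes, known between two molecules, together with allyl–alkenyl Stille macrocyclisations of allylic halides and carbonates. The 14-membered carbocycle closes in the SN2′ (1,4) mode at the distal allyl terminus, whereas the 1,2 mode at the quaternary C12 would give a more strained 12-membered ring and is not expected. No sp3 stereocentre is created: C13 keeps its configuration because its C–O bond is never broken, C8=C9 keeps its E geometry by retention, and the new C11=C12 alkene should be E because the π-allyl intermediate equilibrates through the σ-complex at C12 to the isomer with the large C13 substituent syn. The step needs intramolecular transmetalation to outrun coupling between chains and hydride-shift collapse of the π-allyl alkoxide to an enone or dienol, which high dilution, the weakly bound AsPh3 ligand and the polar medium should secure, while reversible re-closure to the epoxide protects the substrate. Water hydrolyses the stannyl ether at O13 so that lactonisation onto the acrylate ester is avoided and the free C13 hydroxyl of 25 results.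

Compound list

1 | pent-4-yn-1-ol | OCCCC#C | starting material
2 | dimethyl[(1E)-5-(dimethylalumanyloxy)-2-methylpent-1-en-1-yl]alumane | C[Al](C)OCCC/C(C)=C/[Al](C)C | intermediate (not isolated)
3 | (4E)-5-bromo-4-methylpent-4-en-1-ol | OCCC/C(C)=C/Br | intermediate
4 | (4E)-5-bromo-4-methylpent-4-enal | O=CCC/C(C)=C/Br | intermediate
5 | (R)-carvone, (5R)-2-methyl-5-(prop-1-en-2-yl)cyclohex-2-en-1-one | C=C(C)[C@@H]1CC=C(C)C(=O)C1 | starting material
6 | lithium (5R)-2-methyl-5-(prop-1-en-2-yl)cyclohex-1-en-1-olate | C=C(C)[C@@H]1CCC(C)=C(O[Li])C1 | intermediate (not isolated)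
7 | lithium (1RS,4E)-5-bromo-4-methyl-1-[(1R,4R)-1-methyl-2-oxo-4-(prop-1-en-2-yl)cyclohexyl]pent-4-en-1-olate | C=C(C)[C@@H]1CC[C@@](C)(C(=O)C1)C(O[Li])CC/C(C)=C/Br | intermediate (not isolated)
8 | (2R,5R)-2-[(1RS,4E)-5-bromo-4-methyl-1-(trimethylsilyloxy)pent-4-en-1-yl]-2-methyl-5-(prop-1-en-2-yl)cyclohexan-1-one | C=C(C)[C@@H]1CC[C@@](C)(C(=O)C1)C(O[Si](C)(C)C)CC/C(C)=C/Br | intermediate
9 | (4R,7R)-7-[(1RS,4E)-5-bromo-4-methyl-1-(trimethylsilyloxy)pent-4-en-1-yl]-7-methyl-4-(prop-1-en-2-yl)oxepan-2-one | C=C(C)[C@@H]1CC[C@@](C)(OC(=O)C1)C(O[Si](C)(C)C)CC/C(C)=C/Br | intermediate (not isolated)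
10 | (4R,7R)-7-[(1RS,4E)-5-bromo-1-hydroxy-4-methylpent-4-en-1-yl]-7-methyl-4-(prop-1-en-2-yl)oxepan-2-one | C=C(C)[C@@H]1CC[C@@](C)(OC(=O)C1)C(O)CC/C(C)=C/Br | intermediate
11 | (4R,7R)-7-[(4E)-5-bromo-4-methylpent-4-enoyl]-7-methyl-4-(prop-1-en-2-yl)oxepan-2-one | C=C(C)[C@@H]1CC[C@@](C)(OC(=O)C1)C(=O)CC/C(C)=C/Br | intermediate
12 | (4R,7R)-7-[(1S,4E)-5-bromo-1-hydroxy-4-methylpent-4-en-1-yl]-7-methyl-4-(prop-1-en-2-yl)oxepan-2-one | C=C(C)[C@@H]1CC[C@@](C)(OC(=O)C1)[C@@H](O)CC/C(C)=C/Br | intermediate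
13 | (3R,6R,7S,10E)-11-bromo-6,7-dihydroxy-6,10-dimethyl-3-(prop-1-en-2-yl)undec-10-enal | C=C(C)[C@@H](CC=O)CC[C@@](C)(O)[C@@H](O)CC/C(C)=C/Br | intermediate
14 | (2E,5R,8R,9S,12E)-13-bromo-8,9-dihydroxy-2,8,12-trimethyl-5-(prop-1-en-2-yl)trideca-2,12-dienal | C=C(C)[C@@H](C/C=C(\C)C=O)CC[C@@](C)(O)[C@@H](O)CC/C(C)=C/Br | intermediate
15 | (2E,5R,8R,9S,12E)-13-bromo-8-hydroxy-2,8,12-trimethyl-1-oxo-5-(prop-1-en-2-yl)trideca-2,12-dien-9-yl acetate | C=C(C)[C@@H](C/C=C(\C)C=O)CC[C@@](C)(O)[C@@H](OC(C)=O)CC/C(C)=C/Br | intermediate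
16 | (2E,5R,8R,9S,12E)-13-bromo-1,8-dihydroxy-2,8,12-trimethyl-5-(prop-1-en-2-yl)trideca-2,12-dien-9-yl acetate | C=C(C)[C@@H](C/C=C(\C)CO)CC[C@@](C)(O)[C@@H](OC(C)=O)CC/C(C)=C/Br | intermediate
17 | (2S,3S,5R,8R,9S,12E)-13-bromo-2,3-epoxy-1,8-dihydroxy-2,8,12-trimethyl-5-(prop-1-en-2-yl)tridec-12-en-9-yl acetate | C=C(C)[C@@H](C[C@@H]1O[C@@]1(C)CO)CC[C@@](C)(O)[C@@H](OC(C)=O)CC/C(C)=C/Br | intermediate
18 | (2S,3S,5R,8R,9S,12E)-13-bromo-5-(3-chloroprop-1-en-2-yl)-2,3-epoxy-1,8-dihydroxy-2,8,12-trimethyltridec-12-en-9-yl acetate | C=C(CCl)[C@@H](C[C@@H]1O[C@@]1(C)CO)CC[C@@](C)(O)[C@@H](OC(C)=O)CC/C(C)=C/Br | intermediate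
19 | (2S,3S,5R,8R,9S,12E)-13-bromo-2,3-epoxy-1,8-dihydroxy-2,8,12-trimethyl-5-(3-oxoprop-1-en-2-yl)tridec-12-en-9-yl acetate | C=C(C=O)[C@@H](C[C@@H]1O[C@@]1(C)CO)CC[C@@](C)(O)[C@@H](OC(C)=O)CC/C(C)=C/Br | intermediate
20 | 2-[(2S,3S,5R,8R,9S,12E)-9-acetoxy-13-bromo-2,3-epoxy-1,8-dihydroxy-2,8,12-trimethyltridec-12-en-5-yl]prop-2-enoic acid | C=C(C(=O)O)[C@@H](C[C@@H]1O[C@@]1(C)CO)CC[C@@](C)(O)[C@@H](OC(C)=O)CC/C(C)=C/Br | intermediate
21 | (2S,3S,5R,8R,9S,12E)-13-bromo-2,3-epoxy-1,8-dihydroxy-5-(3-methoxy-3-oxoprop-1-en-2-yl)-2,8,12-trimethyltridec-12-en-9-yl acetate | C=C(C(=O)OC)[C@@H](C[C@@H]1O[C@@]1(C)CO)CC[C@@](C)(O)[C@@H](OC(C)=O)CC/C(C)=C/Br | intermediate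
22 | (2S,3S,5R,8R,9S,12E)-2,3-epoxy-1,8-dihydroxy-5-(3-methoxy-3-oxoprop-1-en-2-yl)-2,8,12-trimethyl-13-(trimethylstannyl)tridec-12-en-9-yl acetate | C=C(C(=O)OC)[C@@H](C[C@@H]1O[C@@]1(C)CO)CC[C@@](C)(O)[C@@H](OC(C)=O)CC/C(C)=C/[Sn](C)(C)C | intermediate
23 | (2R,3S,5R,8R,9S,12E)-2,3-epoxy-8-hydroxy-5-(3-methoxy-3-oxoprop-1-en-2-yl)-2,8,12-trimethyl-1-oxo-13-(trimethylstannyl)tridec-12-en-9-yl acetate | C=C(C(=O)OC)[C@@H](C[C@@H]1O[C@@]1(C)C=O)CC[C@@](C)(O)[C@@H](OC(C)=O)CC/C(C)=C/[Sn](C)(C)C | intermediate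
24 | (3S,4S,6R,9R,10S,13E)-3,4-epoxy-9-hydroxy-6-(3-methoxy-3-oxoprop-1-en-2-yl)-3,9,13-trimethyl-14-(trimethylstannyl)tetradeca-1,13-dien-10-yl acetate | C=C(C(=O)OC)[C@@H](C[C@@H]1O[C@@]1(C)C=C)CC[C@@](C)(O)[C@@H](OC(C)=O)CC/C(C)=C/[Sn](C)(C)C | intermediate
25 | methyl 2-[(1R,3S,4E,7E,11S,12R)-11-acetoxy-3,12-dihydroxy-4,8,12-trimethylcyclotetradeca-4,7-dien-1-yl]prop-2-enoate | C=C(C(=O)OC)[C@@H]1CC[C@@](C)(O)[C@@H](OC(C)=O)CC/C(C)=C/C/C=C(\C)[C@@H](O)C1 | target

Total step count: 19. Longest linear sequence: 19 steps (steps 1 to 19 from pent-4-yn-1-ol; 17 steps from (R)-carvone, which enters at step 3).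

Steps most likely to fail

Step 19. Transfer of the alkenyl group from tin may be slower than collapse of the π-allylpalladium alkoxide by hydride shift, or chains may couple with each other instead of closing the ring. The fallback replaces tin by boron, so that the alkoxide set free on ionisation binds boron and triggers the transfer itself (base-free Suzuki–Miyaura coupling of a vinyl epoxide). It sets out from bromide 21. Miyaura borylation (B2pin2, PdCl2(PPh3)2, PPh3, KOPh, toluene, 50 °C) should give the alkenylboronate epoxy alcohol F1. Dess–Martin oxidation should give the epoxy aldehyde F2, and Wittig methylenation the vinyl epoxide boronate F3. Pd(PPh3)4 in THF/H2O at high dilution should then close the same C9–C10 bond, and the route is rejoined at 25.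

Step 3. Proton transfer from the enolisable aldehyde to the hindered enolate, or retro-aldol before the alkoxide is silylated, may return dihydrocarvone; attack on the wrong enolate face would also lower the amount of the needed C4 epimer. The fallback separates enolate formation from bond formation. Enolate 6, made from 5 as before, is trapped with Me3SiCl as the silyl enol ether F4. A TiCl4-mediated Mukaiyama aldol with 4 (CH2Cl2, −78 °C), which is non-basic and irreversible, should give the hydroxy ketone F5. Silylation (Me3SiCl, imidazole) rejoins the route at 8.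

Step 4. Oxidation at the hindered ketone may stall, or the propenyl group may be epoxidised in competition. The fallback lets both oxidations happen and then repairs the alkene. From 8, excess m-chloroperbenzoic acid (NaHCO3, CH2Cl2, rt) should carry out the Baeyer–Villiger step and epoxidise the propenyl group to give the epoxy lactone F6. Stereospecific deoxygenation of the epoxide with lower-valent tungsten chloride (WCl6, n-BuLi, THF) restores the alkene, and acidic work-up removes the silyl ether, which rejoins the route at 10.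

Further compounds

F1 | step 19 | (2S,3S,5R,8R,9S,12E)-2,3-epoxy-1,8-dihydroxy-5-(3-methoxy-3-oxoprop-1-en-2-yl)-2,8,12-trimethyl-13-(4,4,5,5-tetramethyl-1,3,2-dioxaborolan-2-yl)tridec-12-en-9-yl acetate | C=C(C(=O)OC)[C@@H](C[C@@H]1O[C@@]1(C)CO)CC[C@@](C)(O)[C@@H](OC(C)=O)CC/C(C)=C/B1OC(C)(C)C(C)(C)O1
F2 | step 19 | (2R,3S,5R,8R,9S,12E)-2,3-epoxy-8-hydroxy-5-(3-methoxy-3-oxoprop-1-en-2-yl)-2,8,12-trimethyl-1-oxo-13-(4,4,5,5-tetramethyl-1,3,2-dioxaborolan-2-yl)tridec-12-en-9-yl acetate | C=C(C(=O)OC)[C@@H](C[C@@H]1O[C@@]1(C)C=O)CC[C@@](C)(O)[C@@H](OC(C)=O)CC/C(C)=C/B1OC(C)(C)C(C)(C)O1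
F3 | step 19 | (3S,4S,6R,9R,10S,13E)-3,4-epoxy-9-hydroxy-6-(3-methoxy-3-oxoprop-1-en-2-yl)-3,9,13-trimethyl-14-(4,4,5,5-tetramethyl-1,3,2-dioxaborolan-2-yl)tetradeca-1,13-dien-10-yl acetate | C=C(C(=O)OC)[C@@H](C[C@@H]1O[C@@]1(C)C=C)CC[C@@](C)(O)[C@@H](OC(C)=O)CC/C(C)=C/B1OC(C)(C)C(C)(C)O1
F4 | step 3 | trimethyl{[(5R)-2-methyl-5-(prop-1-en-2-yl)cyclohex-1-en-1-yl]oxy}silane | C=C(C)[C@@H]1CCC(C)=C(O[Si](C)(C)C)C1
F5 | step 3 | (2R,5R)-2-[(1RS,4E)-5-bromo-1-hydroxy-4-methylpent-4-en-1-yl]-2-methyl-5-(prop-1-en-2-yl)cyclohexan-1-one | C=C(C)[C@@H]1CC[C@@](C)(C(=O)C1)C(O)CC/C(C)=C/Br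
F6 | step 4 | (4R,7R)-7-[(1RS,4E)-5-bromo-4-methyl-1-(trimethylsilyloxy)pent-4-en-1-yl]-7-methyl-4-[(2RS)-2-methyloxiran-2-yl]oxepan-2-one | CC1(CO1)[C@@H]2CC[C@@](C)(OC(=O)C2)C(O[Si](C)(C)C)CC/C(C)=C/Br
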